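## Retrosynthetic overview
1. Bulbocodin C comes from a tetra-O-benzyl stilbene by one global hydrogenation, which turns C=C into the CH2CH2 bridge and four OBn groups into OH.
2. Key disconnection: both aryl–CH2 bonds (C2 and C4) are cut at once. This gives a 2,4-diiodostilbene and 2 × 4-(benzyloxy)benzaldehyde, whose carbonyl carbon serves as a benzyl-anion equivalent through its NH2-hydrazone (Ni(0), –N2).
3. The bridge C=C comes from 5-(benzyloxy)-2,4-diiodo-3-methoxybenzaldehyde and 3-(benzyloxy)benzaldehyde hydrazone, an aldehyde–aldehyde reductive olefination (Ru(II), –N2, –H2O).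
4. The diiodoaldehyde comes from 3,5-dihydroxybenzaldehyde by C4/C2 diiodination, followed by steric differentiation of the two phenols (BnBr, then MeI).
5. No ring is formed. All four benzene rings are bought and the central ring is only decorated.

Assumption: the target SMILES has no stereocentre and no stereogenic double bond, so the compound is achiral and needs no enantiocontrol. The only stereo-element on the way, an E-alkene, is erased in the last step.

Locants of the central ring used throughout: C1 = CHO/bridge, C2 = I/benzyl, C3 = O(Me), C4 = I/benzyl, C5 = O(H/Bn), C6 = H.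

## Route

Step 1
Reactants: 1 3,5-dihydroxybenzaldehyde
Product: 3 3,5-dihydroxy-2,4-diiodobenzaldehyde, via 3,5-dihydroxy-4-iodobenzaldehyde 2 (not isolated)
Conditions: I2 (2.05 equiv), NaHCO3 (2.3 equiv), H2O–THF, 0 °C to rt; Na2S2O3, acidify only to pH 5
Reagents that add atoms: iodine, II
Why: Electrophilic aromatic iodination of the resorcinol phenolate in aqueous bicarbonate goes kinetically to the carbon between the two oxygens (resorcinol gives 2-iodo- and then 2,4-diiodoresorcinol under these conditions), so the first iodine enters C4 and the second takes one of the two equivalent positions C2/C6, which fixes the 2,4-pattern; no stereocentre is formed.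

Step 2
Reactants: 3 3,5-dihydroxy-2,4-diiodobenzaldehyde
Product: 5 5-(benzyloxy)-2,4-diiodo-3-methoxybenzaldehyde, via 5-(benzyloxy)-3-hydroxy-2,4-diiodobenzaldehyde 4 (not isolated)
Conditions: NaH (2.2 equiv), DMF, 0 °C; BnBr (1.0 equiv), 0 °C, 2 h; then MeI (3 equiv), rt
Reagents that add atoms: benzyl bromide, BrCc1ccccc1; iodomethane, CI
Why: Sequential Williamson etherification of the fully formed dianion, in which the C5 phenoxide (one ortho iodine, more basic) is benzylated much faster than the C3 phenoxide buried between two iodines, and the latter is then capped by the small electrophile MeI in the same pot; no stereocentre is formed.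

Step 3
Reactants: 5 5-(benzyloxy)-2,4-diiodo-3-methoxybenzaldehyde; 6 3-(benzyloxy)benzaldehyde
Product: 8 (E)-1-(benzyloxy)-5-[3-(benzyloxy)styryl]-2,4-diiodo-3-methoxybenzene, via 3-(benzyloxy)benzaldehyde hydrazone 7 (not isolated)
Conditions: 6, N2H4·H2O (1.05 equiv), THF, rt, 1 h; then 5, [Ru(p-cymene)Cl2]2 (cat.), dmpe (cat.), KOtBu (0.5 equiv), CsF, THF, 45 °C
Reagents that add atoms: none
Why: Ru(II)-catalysed hydrazine-mediated reductive carbonyl cross-olefination, in which the hydrazone carbon of 7 adds as a benzyl-anion equivalent to the C=O of the electron-poor aldehyde 5 and base-induced loss of N2 with E1cB loss of hydroxide gives the stilbene (mainly E; the geometry is irrelevant because it is hydrogenated later).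

Step 4 (key step)
Reactants: 8 (E)-1-(benzyloxy)-5-[3-(benzyloxy)styryl]-2,4-diiodo-3-methoxybenzene; 9 4-(benzyloxy)benzaldehyde (3 equiv)
Product: 12 (E)-1-(benzyloxy)-2,4-bis[4-(benzyloxy)benzyl]-5-[3-(benzyloxy)styryl]-3-methoxybenzene, via 4-(benzyloxy)benzaldehyde hydrazone 10 (not isolated), via C4-monobenzylated 2-iodostilbene 11 (not isolated)
Conditions: 9, N2H4·H2O (3.1 equiv), THF, 4 Å MS, rt, 1 h; then 8, Ni(cod)2 (20 mol %), PMe3 (40 mol %), DBU (5 equiv), THF–dioxane, 60–80 °C
Reagents that add atoms: none
Why: Proposed new method: this is a twofold version, at di-ortho-flanked iodides, of the known Ni(0)/PMe3-catalysed cross-coupling of aryl halides with aldehyde NH2-hydrazones (a Wolff–Kishner-type umpolung cross-coupling), in which each C–I bond adds oxidatively to Ni(0), DBU deprotonates the Ni-bound hydrazone 10 to an aza-allyl-type ligand whose former carbonyl carbon is now the nucleophilic terminus, C(sp2)–C(sp3) reductive elimination gives a benzylic diazene that loses N2 and is protonated to ArCH2Ar', so two normally electrophilic carbons (ArI and ArCHO) are joined twice in one flask, the small PMe3 ligand and the iodide leaving groups keep C2 and C4 accessible, the order of the two couplings does not matter, and no stereocentre is formed.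

Step 5
Reactants: 12 (E)-1-(benzyloxy)-2,4-bis[4-(benzyloxy)benzyl]-5-[3-(benzyloxy)styryl]-3-methoxybenzene
Product: 13 Bulbocodin C, 2,4-bis(4-hydroxybenzyl)-5-[2-(3-hydroxyphenyl)ethyl]-3-methoxyphenol
Conditions: H2 (1 atm), 10 % Pd/C, THF–MeOH, rt
Reagents that add atoms: none
Why: Catalytic hydrogenation saturates the stilbene and hydrogenolyses all four aryl benzyl ethers in one operation, while the methyl ether and the diarylmethane C–C bonds are inert; the product is achiral.

## Compound list
1 | 3,5-dihydroxybenzaldehyde | O=Cc1cc(O)cc(O)c1 | starting material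
2 | 3,5-dihydroxy-4-iodobenzaldehyde (not isolated) | O=Cc1cc(O)c(I)c(O)c1 | intermediate
3 | 3,5-dihydroxy-2,4-diiodobenzaldehyde | O=Cc1cc(O)c(I)c(O)c1I | intermediate
4 | 5-(benzyloxy)-3-hydroxy-2,4-diiodobenzaldehyde (not isolated) | O=Cc1cc(OCc2ccccc2)c(I)c(O)c1I | intermediate
5 | 5-(benzyloxy)-2,4-diiodo-3-methoxybenzaldehyde | O=Cc1cc(OCc2ccccc2)c(I)c(OC)c1I | intermediate
6 | 3-(benzyloxy)benzaldehyde | O=Cc1cccc(OCc2ccccc2)c1 | starting material
7 | (E)-[3-(benzyloxy)benzylidene]hydrazine (not isolated) | N/N=C/c1cccc(OCc2ccccc2)c1 | intermediate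
8 | (E)-1-(benzyloxy)-5-[3-(benzyloxy)styryl]-2,4-diiodo-3-methoxybenzene | COc1c(I)c(OCc2ccccc2)cc(/C=C/c2cccc(OCc3ccccc3)c2)c1I | intermediate
9 | 4-(benzyloxy)benzaldehyde | O=Cc1ccc(OCc2ccccc2)cc1 | starting material
10 | (E)-[4-(benzyloxy)benzylidene]hydrazine (not isolated) | N/N=C/c1ccc(OCc2ccccc2)cc1 | intermediate
11 | (E)-1-(benzyloxy)-2-[4-(benzyloxy)benzyl]-5-[3-(benzyloxy)styryl]-4-iodo-3-methoxybenzene (mono-coupled, drawn for C4 first, not isolated) | COc1c(Cc2ccc(OCc3ccccc3)cc2)c(OCc2ccccc2)cc(/C=C/c2cccc(OCc3ccccc3)c2)c1I | intermediate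
12 | (E)-1-(benzyloxy)-2,4-bis[4-(benzyloxy)benzyl]-5-[3-(benzyloxy)styryl]-3-methoxybenzene | COc1c(Cc2ccc(OCc3ccccc3)cc2)c(OCc2ccccc2)cc(/C=C/c2cccc(OCc3ccccc3)c2)c1Cc1ccc(OCc2ccccc2)cc1 | intermediate
13 | Bulbocodin C | COc1c(Cc2ccc(O)cc2)c(O)cc(CCc2cccc(O)c2)c1Cc1ccc(O)cc1 | target

## Step count and risks
Total step count: 5. Longest linear sequence: 5 (1 → 3 → 5 → 8 → 12 → 13).

**Step 4 is the most likely to fail.** Both iodides are flanked on both sides. Hydrodeiodination or N-arylation of the hydrazone may therefore outrun C–C bond formation, or the reaction may stop at 11.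

The fallback sets out from 8 and gives up the hydrazone for a benzylic organometallic. Commercial 4-(benzyloxy)benzyl chloride is inserted with Zn dust/LiCl in THF to give 4-(benzyloxy)benzylzinc chloride F1. This is coupled twice with 8 in a Negishi reaction (Pd-PEPPSI-IPent or Pd(OAc)2/SPhos, THF, 50 °C). The fallback comes back to the route at 12.

**Step 3 is the second risk.** Azine formation between 7 and 5, hydrazone exchange leading to homo-coupled stilbenes, or loss of iodine under the basic Ru conditions can erode the yield.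

The fallback sets out from 5 and replaces the hydrazone by a phosphonate carbanion. Commercial 3-(benzyloxy)benzyl bromide and P(OEt)3 (neat, 130 °C, Arbuzov) give diethyl [3-(benzyloxy)benzyl]phosphonate F2. This undergoes Horner–Wadsworth–Emmons olefination with 5 (NaH, THF, 0 °C to rt). The fallback comes back at 8.

**Step 2 is the third risk.** Benzylation may not discriminate well enough between the two phenoxides.

The fallback sets out from 3 and uses a bulky silyl group in place of kinetic alkylation.
- TBDPSCl/imidazole (DMF, 0 °C) silylates only the open C5–OH, giving 5-[(tert-butyldiphenylsilyl)oxy]-3-hydroxy-2,4-diiodobenzaldehyde F3.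
- Neutral Mitsunobu methylation (MeOH, PPh3, DIAD, THF) of the acidic, flanked C3–OH gives 5-[(tert-butyldiphenylsilyl)oxy]-2,4-diiodo-3-methoxybenzaldehyde F4.
- TBAF/AcOH gives 5-hydroxy-2,4-diiodo-3-methoxybenzaldehyde F5.
- BnBr/K2CO3 in DMF then brings the fallback back at 5.

## Further compounds
F1 | step 4 | 4-(benzyloxy)benzylzinc chloride | Cl[Zn]Cc1ccc(OCc2ccccc2)cc1
F2 | step 3 | diethyl [3-(benzyloxy)benzyl]phosphonate | CCOP(=O)(Cc1cccc(OCc2ccccc2)c1)OCC
F3 | step 2 | 5-[(tert-butyldiphenylsilyl)oxy]-3-hydroxy-2,4-diiodobenzaldehyde | O=Cc1cc(O[Si](c2ccccc2)(c2ccccc2)C(C)(C)C)c(I)c(O)c1I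
F4 | step 2 | 5-[(tert-butyldiphenylsilyl)oxy]-2,4-diiodo-3-methoxybenzaldehyde | O=Cc1cc(O[Si](c2ccccc2)(c2ccccc2)C(C)(C)C)c(I)c(OC)c1I
F5 | step 2 | 5-hydroxy-2,4-diiodo-3-methoxybenzaldehyde | O=Cc1cc(O)c(I)c(OC)c1I
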